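**Plan**

- Retrosynthesis: cut the C3–O ester (rohitukine + 3,4-dimethoxybenzoyl chloride); cut the pyranone ring at O1–C2, C2–C3 and C4–C4a back to a 2,4,6-trimethoxyphenyl piperidine; cut the piperidine at C5–C6 (together with C4–H); cut C3–C4 to a 1-arylvinyl anion and a glycine Weinreb amide.
- Enabling feature: piperidine C4 carries the phloroglucinol-type ring A (chromone C8, flanked by two oxygenated ring carbons), so a cation at C4 is strongly stabilized, and C6 is an N–CH2 carbon at the formaldehyde level. An N-acyliminium carbon (C6) can therefore be attacked by the CH2 end (C5) of a 1-arylvinyl group, and the C4 cation reduced by a silane in the same operation.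
- Forward order: acyclic chain → piperidine (step 7) → acetylation of ring A and closure of the pyranone ring → demethylation → esterification.
- Stereochemistry: C3 (S) from a Corey–Bakshi–Shibata reduction; C4 (R) from hydride delivery anti to the C3 acetoxy group in the key step, which gives the cis relationship.
- Helpers: N-CO2Me (becomes N-CH3 with LiAlH4), N-CH2OMe (iminium precursor), O-acetyl (stereodirecting, blocks a pinacol shift), aryl methyl ethers.

Key step: step 7

Remark: the piperidine is numbered N1, C2, C3 (acyloxy-bearing), C4 (chromone-bearing), C5, C6; the target SMILES corresponds to (3S,4R), with ester oxygen and chromone cis. Compounds 1, 4 and 18 are taken as commercially available.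

**Route**

Step 1
Reactants: 1 N-(methoxycarbonyl)glycine
Product: 2 methyl N-{2-[methoxy(methyl)amino]-2-oxoethyl}carbamate
Conditions: CDI, CH2Cl2, rt; then MeNH(OMe)·HCl, rt; aq. NaHCO3 work-up
Reagents that add atoms: N,O-dimethylhydroxylamine hydrochloride, CNOC.Cl
Why: Amide coupling through the acyl imidazolide gives the Weinreb amide, which later allows a single addition of an organolithium; no stereocentre is involved.

Step 2
Reactants: 2 methyl N-{2-[methoxy(methyl)amino]-2-oxoethyl}carbamate
Product: 3 methyl N-(methoxymethyl)-N-{2-[methoxy(methyl)amino]-2-oxoethyl}carbamate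
Conditions: NaH, THF, 0 °C; MOMCl, 0 °C to rt
Reagents that add atoms: chloromethyl methyl ether, COCCl
Why: N-alkylation of the sodium carbamate installs the N-CH2-OMe group (the latent iminium carbon, future C6) and removes the acidic N–H before the organolithium step.

Step 3
Reactants: 4 1-(2,4,6-trimethoxyphenyl)ethan-1-one
Product: 5 2,4,6-triisopropyl-N'-[1-(2,4,6-trimethoxyphenyl)ethylidene]benzenesulfonohydrazide
Conditions: 2,4,6-triisopropylbenzenesulfonohydrazide, HCl (cat.), MeCN, rt
Reagents that add atoms: 2,4,6-triisopropylbenzenesulfonohydrazide, CC(C)c1cc(C(C)C)c(S(=O)(=O)NN)c(C(C)C)c1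
Why: Acid-catalysed hydrazone condensation; the methyl ketone has a single α-position, so the later Shapiro fragmentation can give only the 1-arylvinyl anion.

Step 4
Reactants: 5 2,4,6-triisopropyl-N'-[1-(2,4,6-trimethoxyphenyl)ethylidene]benzenesulfonohydrazide; 3 methyl N-(methoxymethyl)-N-{2-[methoxy(methyl)amino]-2-oxoethyl}carbamate
Product: 7 methyl N-(methoxymethyl)-N-[2-oxo-3-(2,4,6-trimethoxyphenyl)but-3-en-1-yl]carbamate, via [1-(2,4,6-trimethoxyphenyl)ethenyl]lithium 6 (not isolated)
Conditions: n-BuLi (2.1 equiv), THF, −78 to 0 °C; then 3, −78 °C; cold aq. NH4Cl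
Reagents that add atoms: none
Why: The Shapiro reaction (dianion formation, loss of sulfinate and N2) gives vinyllithium 6, which is acylated by the Weinreb amide through the stable chelated tetrahedral intermediate, so the enone should form without over-addition; the cold quench limits conjugate addition of the liberated hydroxylamine.

Step 5
Reactants: 7 methyl N-(methoxymethyl)-N-[2-oxo-3-(2,4,6-trimethoxyphenyl)but-3-en-1-yl]carbamate
Product: 8 methyl N-[(2S)-2-hydroxy-3-(2,4,6-trimethoxyphenyl)but-3-en-1-yl]-N-(methoxymethyl)carbamate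
Conditions: (S)-2-methyl-CBS-oxazaborolidine (20 mol %), catecholborane, toluene, −78 °C; aq. NaOH work-up
Reagents that add atoms: none
Why: Corey–Bakshi–Shibata reduction; with the 1-arylvinyl group as the large and the CH2N group as the small substituent, the (S)-catalyst should deliver hydride to the face that gives the (S)-alcohol (future C3), and catecholborane at −78 °C avoids hydroboration of the alkene.

Step 6
Reactants: 8 methyl N-[(2S)-2-hydroxy-3-(2,4,6-trimethoxyphenyl)but-3-en-1-yl]-N-(methoxymethyl)carbamate
Product: 9 methyl N-[(2S)-2-acetoxy-3-(2,4,6-trimethoxyphenyl)but-3-en-1-yl]-N-(methoxymethyl)carbamate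
Conditions: Ac2O, pyridine, DMAP (cat.), CH2Cl2, 0 °C to rt
Reagents that add atoms: acetic anhydride, CC(=O)OC(C)=O
Why: DMAP-catalysed acetylation with retention at the carbinol carbon; the acetate protects O-3, disfavours a later pinacol-type shift next to the cation and serves as the stereodirecting group.

Step 7
Reactants: 9 methyl N-[(2S)-2-acetoxy-3-(2,4,6-trimethoxyphenyl)but-3-en-1-yl]-N-(methoxymethyl)carbamate
Product: 12 methyl (3S,4R)-3-acetoxy-4-(2,4,6-trimethoxyphenyl)piperidine-1-carboxylate, via N-acyliminium triflate 10 (not isolated), via benzylic cation triflate 11 (not isolated)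
Conditions: Et3SiH (5 equiv), CH2Cl2 (0.01 M), −78 °C; TMSOTf (1.2 equiv) added last, −78 to −20 °C; aq. NaHCO3
Reagents that add atoms: none
Why: Proposed new method: TMSOTf ionizes the N,O-acetal of 9 to the N-acyliminium ion 10, whose CH2 carbon (future C6) is attacked by the terminal CH2 (future C5) of the 1-arylvinyl group to give the tertiary benzylic cation 11 at C4, strongly stabilized by the 2,4,6-trimethoxyphenyl ring, and Et3SiH then delivers hydride to C4. The closest known reaction types are the N-acyliminium–alkene (aza-Prins) cyclization of N-(alkoxymethyl) homoallyl carbamates, usually ended by halide, formate or proton loss, and the ionic hydrogenation of benzylic cations by silanes, so ending the cyclization by hydride is the untested part. The piperidine closes in a 6-endo-trig mode with both the C=N and the C=C bond inside the new ring, the 5-exo alternative being excluded because it would place the charge on a primary carbon. The new stereocentre C4 is controlled by C3: allylic strain against the twisted aryl group should put the acetoxy group pseudoaxial in the half-chair cation, and hydride should add anti to it (the syn face is also shielded by acetoxy participation), which places aryl and acetoxy cis, that is (3S,4R). The step needs cyclization to outrun direct silane reduction of 10 (secured by the intramolecular, very nucleophilic styrene and high dilution), needs C3 to keep its configuration (the carbamate makes ring closure irreversible, so no cationic 2-aza-Cope equilibration through an achiral enol ester, and the acetate, unlike a free or silylated hydroxyl, disfavours a pinacol-type hydride shift), and needs an aprotic Lewis acid so that the electron-rich styrene is not protonated and reduced before it cyclizes.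

Step 8
Reactants: 12 methyl (3S,4R)-3-acetoxy-4-(2,4,6-trimethoxyphenyl)piperidine-1-carboxylate
Product: 13 (3S,4R)-1-methyl-4-(2,4,6-trimethoxyphenyl)piperidin-3-ol
Conditions: LiAlH4, THF, reflux; H2O, aq. NaOH work-up
Reagents that add atoms: none
Why: LiAlH4 reduces the methyl carbamate to the N-methyl group and cleaves the acetate in one operation (carbamate-to-N-methyl reduction); neither stereocentre is affected.

Step 9
Reactants: 13 (3S,4R)-1-methyl-4-(2,4,6-trimethoxyphenyl)piperidin-3-ol
Product: 14 (3S,4R)-4-(3-acetyl-2-hydroxy-4,6-dimethoxyphenyl)-1-methylpiperidin-3-yl acetate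
Conditions: Ac2O, BF3·OEt2, CH2Cl2, 0 °C to rt; aq. Na2CO3 work-up
Reagents that add atoms: acetic anhydride, CC(=O)OC(C)=O
Why: BF3-promoted Friedel–Crafts acetylation of the electron-rich ring at its free position, with O-acetylation of the alcohol and selective cleavage of the crowded methyl ether between the new acetyl group and the piperidinyl substituent (boron chelation to the ketone), which frees exactly the phenol needed for O1 of the chromone.

Step 10
Reactants: 14 (3S,4R)-4-(3-acetyl-2-hydroxy-4,6-dimethoxyphenyl)-1-methylpiperidin-3-yl acetate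
Product: 16 8-[(3S,4R)-3-hydroxy-1-methylpiperidin-4-yl]-5,7-dimethoxy-2-methyl-4H-chromen-4-one, via 1,3-diketone 15 (not isolated)
Conditions: NaH, EtOAc, reflux; then conc. HCl, rt; aq. NaHCO3 work-up
Reagents that add atoms: ethyl acetate, CCOC(C)=O
Why: Claisen condensation of the ketone enolate with ethyl acetate gives the 1,3-diketone (the O-acetyl group is lost by ethanolysis), and acid-catalysed cyclodehydration closes the pyranone ring (2-methylchromone synthesis).

Step 11
Reactants: 16 8-[(3S,4R)-3-hydroxy-1-methylpiperidin-4-yl]-5,7-dimethoxy-2-methyl-4H-chromen-4-one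
Product: 17 5,7-dihydroxy-8-[(3S,4R)-3-hydroxy-1-methylpiperidin-4-yl]-2-methyl-4H-chromen-4-one (rohitukine)
Conditions: pyridine hydrochloride (excess), 180 °C
Reagents that add atoms: none
Why: Aryl methyl ether cleavage by molten pyridinium chloride (chloride attacks the methyl groups of the protonated ethers); the secondary alcohol and the stereocentres are not touched.

Step 12
Reactants: 17 rohitukine; 18 3,4-dimethoxybenzoyl chloride
Product: 20 (3S,4R)-4-(5,7-dihydroxy-2-methyl-4-oxo-4H-chromen-8-yl)-1-methylpiperidin-3-yl 3,4-dimethoxybenzoate (chrotacumine D), via tris(3,4-dimethoxybenzoate) 19 (not isolated)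
Conditions: 18 (4 equiv), pyridine, DMAP (cat.), 50 °C; then pyrrolidine, 0 °C to rt; aq. NaHCO3 work-up
Reagents that add atoms: none
Why: Exhaustive acylation followed by chemoselective aminolysis: the two aryl esters (phenoxide leaving groups) should be cleaved by pyrrolidine far faster than the hindered alkyl 3,4-dimethoxybenzoate, so only the C3 ester remains, and acylation at oxygen retains configuration.

**Compound list**

1 | N-(methoxycarbonyl)glycine | COC(=O)NCC(=O)O | starting material
2 | methyl N-{2-[methoxy(methyl)amino]-2-oxoethyl}carbamate | COC(=O)NCC(=O)N(C)OC | intermediate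
3 | methyl N-(methoxymethyl)-N-{2-[methoxy(methyl)amino]-2-oxoethyl}carbamate | COCN(CC(=O)N(C)OC)C(=O)OC | intermediate
4 | 1-(2,4,6-trimethoxyphenyl)ethan-1-one | CC(=O)c1c(OC)cc(OC)cc1OC | starting material
5 | 2,4,6-triisopropyl-N'-[1-(2,4,6-trimethoxyphenyl)ethylidene]benzenesulfonohydrazide | CC(=NNS(=O)(=O)c1c(C(C)C)cc(C(C)C)cc1C(C)C)c2c(OC)cc(OC)cc2OC | intermediate
6 | [1-(2,4,6-trimethoxyphenyl)ethenyl]lithium (formed in the flask in step 4) | [Li]C(=C)c1c(OC)cc(OC)cc1OC | intermediate
7 | methyl N-(methoxymethyl)-N-[2-oxo-3-(2,4,6-trimethoxyphenyl)but-3-en-1-yl]carbamate | COCN(CC(=O)C(=C)c1c(OC)cc(OC)cc1OC)C(=O)OC | intermediate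
8 | methyl N-[(2S)-2-hydroxy-3-(2,4,6-trimethoxyphenyl)but-3-en-1-yl]-N-(methoxymethyl)carbamate | COCN(C[C@@H](O)C(=C)c1c(OC)cc(OC)cc1OC)C(=O)OC | intermediate
9 | methyl N-[(2S)-2-acetoxy-3-(2,4,6-trimethoxyphenyl)but-3-en-1-yl]-N-(methoxymethyl)carbamate | COCN(C[C@@H](OC(C)=O)C(=C)c1c(OC)cc(OC)cc1OC)C(=O)OC | intermediate
10 | N-[(2S)-2-acetoxy-3-(2,4,6-trimethoxyphenyl)but-3-en-1-yl]-N-(methoxycarbonyl)methaniminium triflate (formed in the flask in step 7) | C=[N+](C[C@@H](OC(C)=O)C(=C)c1c(OC)cc(OC)cc1OC)C(=O)OC.[O-]S(=O)(=O)C(F)(F)F | intermediate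
11 | (3S)-3-acetoxy-1-(methoxycarbonyl)-4-(2,4,6-trimethoxyphenyl)piperidin-4-ylium triflate (formed in the flask in step 7) | CC(=O)O[C@@H]1CN(C(=O)OC)CC[C+]1c2c(OC)cc(OC)cc2OC.[O-]S(=O)(=O)C(F)(F)F | intermediate
12 | methyl (3S,4R)-3-acetoxy-4-(2,4,6-trimethoxyphenyl)piperidine-1-carboxylate | CC(=O)O[C@@H]1CN(C(=O)OC)CC[C@@H]1c2c(OC)cc(OC)cc2OC | intermediate
13 | (3S,4R)-1-methyl-4-(2,4,6-trimethoxyphenyl)piperidin-3-ol | O[C@@H]1CN(C)CC[C@@H]1c2c(OC)cc(OC)cc2OC | intermediate
14 | (3S,4R)-4-(3-acetyl-2-hydroxy-4,6-dimethoxyphenyl)-1-methylpiperidin-3-yl acetate | CC(=O)O[C@@H]1CN(C)CC[C@@H]1c2c(O)c(C(C)=O)c(OC)cc2OC | intermediate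
15 | 1-{2-hydroxy-3-[(3S,4R)-3-hydroxy-1-methylpiperidin-4-yl]-4,6-dimethoxyphenyl}butane-1,3-dione (formed in the flask in step 10) | O[C@@H]1CN(C)CC[C@@H]1c2c(O)c(C(=O)CC(C)=O)c(OC)cc2OC | intermediate
16 | 8-[(3S,4R)-3-hydroxy-1-methylpiperidin-4-yl]-5,7-dimethoxy-2-methyl-4H-chromen-4-one | O[C@@H]1CN(C)CC[C@@H]1c2c(OC)cc(OC)c3c(=O)cc(C)oc23 | intermediate
17 | 5,7-dihydroxy-8-[(3S,4R)-3-hydroxy-1-methylpiperidin-4-yl]-2-methyl-4H-chromen-4-one (rohitukine) | O[C@@H]1CN(C)CC[C@@H]1c2c(O)cc(O)c3c(=O)cc(C)oc23 | intermediate
18 | 3,4-dimethoxybenzoyl chloride | COc1ccc(C(Cl)=O)cc1OC | starting material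
19 | (3S,4R)-4-[5,7-bis(3,4-dimethoxybenzoyloxy)-2-methyl-4-oxo-4H-chromen-8-yl]-1-methylpiperidin-3-yl 3,4-dimethoxybenzoate (formed in the flask in step 12) | COc1ccc(cc1OC)C(=O)O[C@@H]2CN(C)CC[C@@H]2c3c(OC(=O)c4ccc(OC)c(OC)c4)cc(OC(=O)c5ccc(OC)c(OC)c5)c6c(=O)cc(C)oc36 | intermediate
20 | (3S,4R)-4-(5,7-dihydroxy-2-methyl-4-oxo-4H-chromen-8-yl)-1-methylpiperidin-3-yl 3,4-dimethoxybenzoate (chrotacumine D) | COc1ccc(C(=O)O[C@@H]2CN(C)CC[C@@H]2c2c(O)cc(O)c3c(=O)cc(C)oc23)cc1OC | target

**Step count and risks**

Total: 12 steps. Longest linear sequence: 11 steps (steps 1, 2 and 4 to 12, starting from 1).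

Step 7 (proposed new method). What may go wrong: hydride transfer from Et3SiH to the N-acyliminium ion before ring closure; hydride delivery syn to the acetoxy group or to the acetoxonium carbon, which would erode the cis selectivity; intermolecular amidoalkylation of the trimethoxyphenyl ring. Fallback with known chemistry, setting out from 9: the cyclization is run without silane (BF3·OEt2, 2,6-di-tert-butyl-4-methylpyridine, CH2Cl2, −78 °C), an N-acyliminium–alkene cyclization ended by loss of the C5 proton, to give methyl (3S)-3-acetoxy-4-(2,4,6-trimethoxyphenyl)-3,6-dihydro-2H-pyridine-1-carboxylate F1. The reduction is then done as a separate catalytic hydrogenation (H2, 5% Rh/Al2O3, EtOAc), which should add hydrogen to the face opposite the allylic acetoxy group; the route is rejoined at 12.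

Step 4. What may go wrong: deprotonation by n-BuLi at the ring positions flanked by two methoxy groups in competition with dianion formation, or incomplete fragmentation of the hindered hydrazone dianion. Fallback, setting out from 4: condensation with N2H4·H2O (EtOH, reflux) gives [1-(2,4,6-trimethoxyphenyl)ethylidene]hydrazine F2. Barton vinyl iodide synthesis (I2, tetramethylguanidine, Et2O) gives 2-(1-iodoethenyl)-1,3,5-trimethoxybenzene F3. Iodine–lithium exchange (t-BuLi, 2 equiv, Et2O, −78 °C) gives 6, which is acylated with 3 as in step 4; the route is rejoined at 6.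

Step 5. What may go wrong: poor facial selectivity if the oxazaborolidine does not distinguish the 1-arylvinyl from the CH2N substituent, or competing conjugate reduction. Fallback, setting out from 7: Luche reduction (NaBH4, CeCl3·7H2O, MeOH, −40 °C) gives racemic methyl N-[2-hydroxy-3-(2,4,6-trimethoxyphenyl)but-3-en-1-yl]-N-(methoxymethyl)carbamate F4. Kinetic resolution by acetylation (Candida antarctica lipase B, vinyl acetate, MTBE) should, by the empirical rule for secondary alcohols with the arylvinyl group as the large substituent, acetylate the (S)-enantiomer; the slower enantiomer is removed by chromatography and the route is rejoined directly at 9.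

**Further compounds**

F1 | step 7 | methyl (3S)-3-acetoxy-4-(2,4,6-trimethoxyphenyl)-3,6-dihydro-2H-pyridine-1-carboxylate | CC(=O)O[C@@H]1CN(C(=O)OC)CC=C1c2c(OC)cc(OC)cc2OC
F2 | step 4 | [1-(2,4,6-trimethoxyphenyl)ethylidene]hydrazine | CC(=NN)c1c(OC)cc(OC)cc1OC
F3 | step 4 | 2-(1-iodoethenyl)-1,3,5-trimethoxybenzene | C=C(I)c1c(OC)cc(OC)cc1OC
F4 | step 5 | methyl N-[2-hydroxy-3-(2,4,6-trimethoxyphenyl)but-3-en-1-yl]-N-(methoxymethyl)carbamate (racemic) | COCN(CC(O)C(=C)c1c(OC)cc(OC)cc1OC)C(=O)OC
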